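**Plan**

1. Retrosynthesis: (i) cut the lactone C12–O bond and the ring bond C6–C7 (allyl metal at C13 adding to a C6 enal); (ii) cut C2–C3 and C1–C10 of the furanone together, as a (3+2) cycloaddition of a carbonyl ylide C3–O1–C10 with a ketene equivalent (C1–C2); (iii) cut O1–C10 (carbenoid at C10, C9 as ketone) and unfold C3 into an ester on O8.
2. Enabling feature: O1 bridges C3 and C10, and C10 is flanked by the oxygenated carbons C9 and C8. A C9 ketone can therefore activate a diazo group at C10, and the C8 oxygen can hold C3 as an ester carbonyl, so that the ylide sits in a temporary six-membered ring C10–C9–C8–O8–C3–O1. With C3 at the acid level, C2=C3 arises by loss of O8, which frees the hydroxyl that carries the side chain; the C9 ketone is later reduced to the C9 carbinol.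
3. Forward: C7–C13 enoate with C8/C9 from D-glyceraldehyde acetonide → C8 ester with the (Z)-C3–C6 acid → α-diazo ethyl ketone → ylide cycloaddition and acid unveiling give furanone ring A → C8 acylation, C9 reduction → allylchromium closure of the ten-membered ring B and lactone ring C.
4. Stereochemistry: C8 from D-glyceraldehyde; C10 by addition to the ylide face opposite the C8 side chain; C9 by Felkin–Anh reduction; C6/C7 in the ring closure; the side-chain centre from (R)-2-methylbutanoic acid; the Z C4=C5 olefin from 3-methylfuran-2(5H)-one.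

Key step: step 9

Remark: atoms are numbered as in the target throughout (C1 furanone C=O, C2 furanone CH, C3 furanone C–O carbon, C4=C5 ring olefin, C6 lactone carbinol, C7–C10 the stereogenic chain, C11–C13 the methylene lactone carbons, O1 furanone oxygen, O8 the oxygen on C8); the side chain is taken as (R)-2-methylbutanoate, as the SMILES states; TBS = tert-butyldimethylsilyl, PMB = 4-methoxybenzyl.

**Route**

Step 1
Reactants: 1 4-methoxybenzyl alcohol; 2 methyl 2-(dimethoxyphosphoryl)prop-2-enoate; 3 (R)-2,2-dimethyl-1,3-dioxolane-4-carbaldehyde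
Product: 5 (E)-enoate acetonide, via phosphonate carbanion sodium salt 4 (not isolated)
Conditions: NaH (1.05 equiv), 1, THF, 0 °C; 2, −40 °C; then 3, −40 → 0 °C
Reagents that add atoms: none
Why: oxa-Michael addition of the alkoxide to the vinylphosphonate gives carbanion 4, which olefinates the aldehyde (Horner–Wadsworth–Emmons); the α-branched phosphonoacetate should favour the E isomer (ester trans to the dioxolane; a minor Z isomer would lactonise in step 2 and be removed), and C8 is taken from D-glyceraldehyde.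

Step 2
Reactants: 5 (E)-enoate acetonide
Product: 6 (4S)-4,5-diol
Conditions: AcOH/H2O (4:1), 40 °C
Reagents that add atoms: none
Why: acid-catalysed acetal hydrolysis frees the C8/C9 diol while the PMB ether survives, and the E geometry (C8 trans to the ester) rules out lactonisation.

Step 3
Reactants: 6 (4S)-4,5-diol
Product: 7 (2S)-α-hydroxy acid
Conditions: TEMPO (0.2 equiv), PhI(OAc)2 (2.5 equiv), MeCN/H2O (1:1), 0 °C → rt
Reagents that add atoms: water (O)
Why: the TEMPO/PhI(OAc)2 oxidation is selective for the primary C9 alcohol and in water carries the aldehyde hydrate on to the acid, without touching the secondary C8 alcohol or its configuration.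

Step 4
Reactants: 7 (2S)-α-hydroxy acid
Product: 8 allyl ester
Conditions: allyl bromide (1.2 equiv), KHCO3 (1.5 equiv), DMF, rt
Reagents that add atoms: allyl bromide (C=CCBr)
Why: SN2 O-alkylation of the potassium carboxylate under weakly basic conditions masks C9 as an allyl ester and leaves the C8 alcohol free and configurationally intact.

Step 5
Reactants: 9 3-methylfuran-2(5H)-one
Product: 12 (2Z)-4-(TBS-oxy)-2-methylbut-2-enoic acid, via potassium (2Z)-4-hydroxy-2-methylbut-2-enoate 10 (not isolated), via bis-silyl ester ether 11 (not isolated)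
Conditions: KOH (1.05 equiv), MeOH/H2O, rt, evaporate; TBSCl (2.3 equiv), imidazole, DMF, rt; K2CO3 (0.2 equiv), THF/H2O, 0 °C, then pH 5
Reagents that add atoms: potassium hydroxide ([K+].[OH-]); tert-butyldimethylsilyl chloride (CC(C)(C)[Si](C)(C)Cl)
Why: saponification of the butenolide gives the hydroxy acid salt with the Z geometry fixed by the ring; exhaustive silylation and selective hydrolysis of the labile silyl ester then give the Z acid, which can no longer relactonise.

Step 6
Reactants: 8 allyl ester; 12 (2Z)-4-(TBS-oxy)-2-methylbut-2-enoic acid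
Product: 14 C8 ester (tethered diester), via mixed anhydride 13 (not isolated)
Conditions: 12 (1.3 equiv), 2,4,6-trichlorobenzoyl chloride (1.3 equiv), Et3N (1.5 equiv), toluene, rt; then 8, DMAP (1.5 equiv), rt
Reagents that add atoms: none
Why: Yamaguchi esterification through mixed anhydride 13 acylates the C8 alcohol with retention and, as for angelate esters, without Z to E isomerisation of the 2-methylbut-2-enoyl unit; this ester is the tether that will deliver C3 and O1.

Step 7
Reactants: 14 C8 ester (tethered diester)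
Product: 15 C9 carboxylic acid
Conditions: Pd(PPh3)4 (2 mol %), morpholine (2 equiv), THF, 0 °C
Reagents that add atoms: none
Why: Tsuji–Trost deallylation, in which zerovalent palladium ionises the primary allyl ester far faster than the hindered secondary allylic carboxylate at C8 and morpholine traps the allyl group.

Step 8
Reactants: 15 C9 carboxylic acid; 16 N-ethyl-N-nitrosourea
Product: 19 α-diazo ethyl ketone, via acid chloride 17 (not isolated), via diazoethane 18 (not isolated)
Conditions: Me2C=C(Cl)NMe2 (1.2 equiv), CH2Cl2, 0 °C; then CH3CHN2 (18, 3 equiv, from 16 and aq. KOH in Et2O at −20 °C, dried over KOH), Et2O, −30 → 0 °C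
Reagents that add atoms: none
Why: neutral formation of the acid chloride and acylation of diazoethane (Arndt–Eistert-type diazoketone synthesis, a second equivalent of diazoethane taking up HCl) install C10 with its methyl group as a diazo carbon activated by the C9 carbonyl; the low temperature protects the acidic C8–H.

Step 9
Reactants: 19 α-diazo ethyl ketone; 20 1,1-diethoxyethene
Product: 22 2,8-dioxabicyclo[3.2.1]octanone cycloadduct, via carbonyl ylide 21 (not isolated)
Conditions: Rh2(O2CtBu)4 (2 mol %), 20 (5 equiv), CH2Cl2, 4 Å MS, −40 → 0 °C, 19 added over 2 h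
Reagents that add atoms: none
Why: Rh2(O2CtBu)4 converts 19 into the rhodium carbenoid at C10, which is captured by the carbonyl oxygen of the C8 ester (six-membered closure by O-attack on the carbenoid, ring C10–C9–C8–O8–C3–O1) to give carbonyl ylide 21, and 21 adds 20 in a suprafacial (3+2) cycloaddition that closes the five-membered ring O1–C10–C1–C2–C3 and forms C2–C3 and C1–C10 at once. The closest known reaction type is the tandem rhodium-carbenoid cyclisation/1,3-dipolar cycloaddition of α-diazo ketones that carry a δ-carbonyl group, esters included, which is an established entry to 2,8-dioxabicyclo[3.2.1]octanes. Regiochemistry should be polarity-matched: the nucleophilic CH2 of 20 bonds to the oxocarbenium-like C3 and the acetal carbon to the enolate-like C10 (LUMO of the dipole, HOMO of the alkene). The new stereocentre C10 (and the transient one at C3) is set by the face of the nearly planar ylide ring that 20 attacks, anti to the C7 side chain on C8, which gives 10R from 8S. The step needs capture of the carbenoid by the ester oxygen to outrun 1,2-hydride shift from the C10 methyl group and direct attack on 20; the s-cis ester geometry (1,6-relationship), the bulky electron-rich pivalate ligands, the low temperature and slow addition of 19 should secure this. C3 enters at the carboxylic acid level and C1 at the ketone level, so no redox step is needed to reach ring A.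

Step 10
Reactants: 22 2,8-dioxabicyclo[3.2.1]octanone cycloadduct
Product: 23 furanone hydroxy ketone
Conditions: PPTS (0.3 equiv), acetone/H2O (10:1), 50 °C
Reagents that add atoms: water (O)
Why: acid hydrolysis of the C1 diethyl ketal unmasks the ketone, and the bicyclic ketal at C3 then loses the C8 alkoxide and a C2 proton (β-alkoxy ketone elimination), so the temporary ring opens to the 3(2H)-furanone (a vinylogous ester and the thermodynamic sink) with the C8 hydroxyl free and no stereocentre touched.

Step 11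
Reactants: 23 furanone hydroxy ketone; 24 (R)-2-methylbutanoic acid
Product: 25 C8 (R)-2-methylbutanoate
Conditions: 24 (1.5 equiv), DIC (1.6 equiv), DMAP (0.1 equiv), CH2Cl2, 0 °C
Reagents that add atoms: none
Why: Steglich esterification of the only free hydroxyl (C8) installs the side chain with its stereocentre taken from 24; catalytic DMAP at 0 °C should limit epimerisation of C8 and of the α-branched acid.

Step 12
Reactants: 25 C8 (R)-2-methylbutanoate
Product: 26 (9R)-alcohol
Conditions: NaBH4 (1.0 equiv), MeOH/CH2Cl2 (1:1), −78 °C; AcOH quench at −78 °C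
Reagents that add atoms: none
Why: hydride addition to the C9 ketone (the most electrophilic carbonyl; the vinylogous ester of ring A and the enoate are inert at −78 °C) under non-chelating conditions should follow the polar Felkin–Anh model at C8 (C8–O anti to the hydride, approach past C8–H) and give the 8,9-syn 9R alcohol, the dipole-minimised rotamer about C9–C10 (C9=O anti to the furanone C=O) exposing the same face.

Step 13
Reactants: 26 (9R)-alcohol
Product: 27 C13 allylic alcohol
Conditions: DDQ (1.3 equiv), CH2Cl2/pH 7 buffer (10:1), 0 °C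
Reagents that add atoms: none
Why: oxidative PMB cleavage by DDQ (benzylic hydride abstraction, hemiacetal hydrolysis) frees the C13 alcohol under neutral conditions that leave the silyl ether and the 8,9-diol monoester in place.

Step 14
Reactants: 27 C13 allylic alcohol
Product: 28 C13 allylic bromide
Conditions: CBr4 (1.3 equiv), PPh3 (1.3 equiv), CH2Cl2, −20 → 0 °C
Reagents that add atoms: carbon tetrabromide (BrC(Br)(Br)Br)
Why: Appel bromination converts the unhindered primary allylic alcohol into the bromide under neutral conditions, in preference to the hindered secondary C9 alcohol, with the olefin geometry kept.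

Step 15
Reactants: 28 C13 allylic bromide
Product: 29 C6 allylic alcohol
Conditions: HF (48 % aq., 5 equiv), MeCN, 0 °C
Reagents that add atoms: none
Why: acidic fluoride cleaves the primary silyl ether without the base that would trigger acyl migration between O8 and O9 or substitution of the allylic bromide.

Step 16
Reactants: 29 C6 allylic alcohol
Product: 30 (Z)-enal
Conditions: activated MnO2 (15 equiv), CH2Cl2, rt, dark
Reagents that add atoms: none
Why: MnO2 oxidises only the allylic C6 alcohol (the C9 alcohol is not allylic) to the enal under neutral conditions that should preserve the Z C4=C5 geometry.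

Step 17
Reactants: 30 (Z)-enal
Product: 32 target CNP0146060.1, via ring B hydroxy ester 31 (not isolated)
Conditions: CrCl2 (6 equiv), THF (0.002 M), rt, 30 added over 6 h; aqueous work-up; then TsOH·H2O (0.1 equiv), CH2Cl2, rt
Reagents that add atoms: none
Why: two equivalents of divalent chromium turn the bromide into an allylchromium species, whose γ-carbon C7 adds chemoselectively to the C6 aldehyde (intramolecular Nozaki–Hiyama/Barbier allylation through a six-membered chair transition state) and closes ring B; with C5 and C8 antiperiplanar across the forming bond, as the medium ring should prefer, the anti adduct (6R,7S) is expected, and acid then closes the trans-fused lactone ring C with loss of methanol.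

**Compound list**

1 | 4-methoxybenzyl alcohol | COc1ccc(CO)cc1 | starting material
2 | methyl 2-(dimethoxyphosphoryl)prop-2-enoate | COC(=O)C(=C)P(=O)(OC)OC | starting material
3 | (R)-2,2-dimethyl-1,3-dioxolane-4-carbaldehyde | O=C[C@H]1COC(C)(C)O1 | starting material
4 | sodium salt of the carbanion of methyl 2-(dimethoxyphosphoryl)-3-(PMB-oxy)propanoate | [Na+].COC(=O)[C-](COCc1ccc(OC)cc1)P(=O)(OC)OC | intermediate
5 | methyl (2E)-3-[(4S)-2,2-dimethyl-1,3-dioxolan-4-yl]-2-[(PMB-oxy)methyl]prop-2-enoate | COC(=O)/C(COCc1ccc(OC)cc1)=C/[C@H]1COC(C)(C)O1 | intermediate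
6 | methyl (2E,4S)-4,5-dihydroxy-2-[(PMB-oxy)methyl]pent-2-enoate | COC(=O)/C(COCc1ccc(OC)cc1)=C/[C@H](O)CO | intermediate
7 | (2S,3E)-2-hydroxy-5-methoxy-4-[(PMB-oxy)methyl]-5-oxopent-3-enoic acid | COC(=O)/C(COCc1ccc(OC)cc1)=C/[C@H](O)C(=O)O | intermediate
8 | 5-methyl 1-prop-2-en-1-yl (2S,3E)-2-hydroxy-4-[(PMB-oxy)methyl]pent-3-enedioate | COC(=O)/C(COCc1ccc(OC)cc1)=C/[C@H](O)C(=O)OCC=C | intermediate
9 | 3-methylfuran-2(5H)-one | CC1=CCOC1=O | starting material
10 | potassium (2Z)-4-hydroxy-2-methylbut-2-enoate | [K+].[O-]C(=O)/C(C)=C\CO | intermediate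
11 | tert-butyldimethylsilyl (2Z)-4-(TBS-oxy)-2-methylbut-2-enoate | CC(C)(C)[Si](C)(C)OC(=O)/C(C)=C\CO[Si](C)(C)C(C)(C)C | intermediate
12 | (2Z)-4-(TBS-oxy)-2-methylbut-2-enoic acid | OC(=O)/C(C)=C\CO[Si](C)(C)C(C)(C)C | intermediate
13 | mixed anhydride of 12 and 2,4,6-trichlorobenzoic acid | O=C(OC(=O)/C(C)=C\CO[Si](C)(C)C(C)(C)C)c1c(Cl)cc(Cl)cc1Cl | intermediate
14 | 5-methyl 1-prop-2-en-1-yl (2S,3E)-2-{[(2Z)-4-(TBS-oxy)-2-methylbut-2-enoyl]oxy}-4-[(PMB-oxy)methyl]pent-3-enedioate | COC(=O)/C(COCc1ccc(OC)cc1)=C/[C@H](OC(=O)/C(C)=C\CO[Si](C)(C)C(C)(C)C)C(=O)OCC=C | intermediate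
15 | (2S,3E)-2-{[(2Z)-4-(TBS-oxy)-2-methylbut-2-enoyl]oxy}-5-methoxy-4-[(PMB-oxy)methyl]-5-oxopent-3-enoic acid | COC(=O)/C(COCc1ccc(OC)cc1)=C/[C@H](OC(=O)/C(C)=C\CO[Si](C)(C)C(C)(C)C)C(=O)O | intermediate
16 | N-ethyl-N-nitrosourea | CCN(N=O)C(N)=O | starting material
17 | acid chloride of 15 | COC(=O)/C(COCc1ccc(OC)cc1)=C/[C@H](OC(=O)/C(C)=C\CO[Si](C)(C)C(C)(C)C)C(=O)Cl | intermediate
18 | diazoethane | CC=[N+]=[N-] | intermediate
19 | methyl (2E,4S)-4-{[(2Z)-4-(TBS-oxy)-2-methylbut-2-enoyl]oxy}-6-diazo-2-[(PMB-oxy)methyl]-5-oxohept-2-enoate | COC(=O)/C(COCc1ccc(OC)cc1)=C/[C@H](OC(=O)/C(C)=C\CO[Si](C)(C)C(C)(C)C)C(=O)C(C)=[N+]=[N-] | intermediate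
20 | 1,1-diethoxyethene (ketene diethyl acetal) | C=C(OCC)OCC | starting material
21 | carbonyl ylide: 5-oxo-1,3-dioxan-1-ium-6-ide ring made of C10, C9, C8, O8, C3 and O1, with methyl on C10, the (Z)-butenyl chain on C3 and the (E)-enoate chain on C8 (S) | C[C-]1C(=O)[C@H](/C=C(\COCc2ccc(OC)cc2)C(=O)OC)OC(/C(C)=C\CO[Si](C)(C)C(C)(C)C)=[O+]1 | intermediate
22 | methyl (2E)-3-[(1S,3S,5R)-1-[(2Z)-4-(TBS-oxy)but-2-en-2-yl]-6,6-diethoxy-5-methyl-4-oxo-2,8-dioxabicyclo[3.2.1]octan-3-yl]-2-[(PMB-oxy)methyl]prop-2-enoate (enoate chain anti to the C6–C7 bridge) | O=C1[C@H](/C=C(\COCc2ccc(OC)cc2)C(=O)OC)O[C@@]3(/C(C)=C\CO[Si](C)(C)C(C)(C)C)CC(OCC)(OCC)[C@]1(C)O3 | intermediate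
23 | methyl (2E,4S)-5-[(2S)-5-[(2Z)-4-(TBS-oxy)but-2-en-2-yl]-2-methyl-3-oxo-2,3-dihydrofuran-2-yl]-4-hydroxy-2-[(PMB-oxy)methyl]-5-oxopent-2-enoate (C10 arranged as in the target; the descriptor differs because C9 is a ketone) | O=C1C=C(/C(C)=C\CO[Si](C)(C)C(C)(C)C)O[C@]1(C)C(=O)[C@@H](O)/C=C(\COCc2ccc(OC)cc2)C(=O)OC | intermediate
24 | (R)-2-methylbutanoic acid | CC[C@@H](C)C(=O)O | starting material
25 | methyl (2E,4S)-5-[(2S)-5-[(2Z)-4-(TBS-oxy)but-2-en-2-yl]-2-methyl-3-oxo-2,3-dihydrofuran-2-yl]-4-{[(2R)-2-methylbutanoyl]oxy}-2-[(PMB-oxy)methyl]-5-oxopent-2-enoate | O=C1C=C(/C(C)=C\CO[Si](C)(C)C(C)(C)C)O[C@]1(C)C(=O)[C@@H](OC(=O)[C@H](C)CC)/C=C(\COCc2ccc(OC)cc2)C(=O)OC | intermediate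
26 | methyl (2E,4S,5R)-5-[(2R)-5-[(2Z)-4-(TBS-oxy)but-2-en-2-yl]-2-methyl-3-oxo-2,3-dihydrofuran-2-yl]-5-hydroxy-4-{[(2R)-2-methylbutanoyl]oxy}-2-[(PMB-oxy)methyl]pent-2-enoate | O=C1C=C(/C(C)=C\CO[Si](C)(C)C(C)(C)C)O[C@]1(C)[C@H](O)[C@@H](OC(=O)[C@H](C)CC)/C=C(\COCc2ccc(OC)cc2)C(=O)OC | intermediate
27 | methyl (2E,4S,5R)-5-[(2R)-5-[(2Z)-4-(TBS-oxy)but-2-en-2-yl]-2-methyl-3-oxo-2,3-dihydrofuran-2-yl]-5-hydroxy-2-(hydroxymethyl)-4-{[(2R)-2-methylbutanoyl]oxy}pent-2-enoate | O=C1C=C(/C(C)=C\CO[Si](C)(C)C(C)(C)C)O[C@]1(C)[C@H](O)[C@@H](OC(=O)[C@H](C)CC)/C=C(\CO)C(=O)OC | intermediate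
28 | methyl (2Z,4S,5R)-2-(bromomethyl)-5-[(2R)-5-[(2Z)-4-(TBS-oxy)but-2-en-2-yl]-2-methyl-3-oxo-2,3-dihydrofuran-2-yl]-5-hydroxy-4-{[(2R)-2-methylbutanoyl]oxy}pent-2-enoate | O=C1C=C(/C(C)=C\CO[Si](C)(C)C(C)(C)C)O[C@]1(C)[C@H](O)[C@@H](OC(=O)[C@H](C)CC)/C=C(\CBr)C(=O)OC | intermediate
29 | methyl (2Z,4S,5R)-2-(bromomethyl)-5-hydroxy-5-[(2R)-5-[(2Z)-4-hydroxybut-2-en-2-yl]-2-methyl-3-oxo-2,3-dihydrofuran-2-yl]-4-{[(2R)-2-methylbutanoyl]oxy}pent-2-enoate | O=C1C=C(/C(C)=C\CO)O[C@]1(C)[C@H](O)[C@@H](OC(=O)[C@H](C)CC)/C=C(\CBr)C(=O)OC | intermediate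
30 | methyl (2Z,4S,5R)-2-(bromomethyl)-5-hydroxy-5-[(2R)-2-methyl-3-oxo-5-[(2Z)-4-oxobut-2-en-2-yl]-2,3-dihydrofuran-2-yl]-4-{[(2R)-2-methylbutanoyl]oxy}pent-2-enoate | O=C1C=C(/C(C)=C\C=O)O[C@]1(C)[C@H](O)[C@@H](OC(=O)[C@H](C)CC)/C=C(\CBr)C(=O)OC | intermediate
31 | methyl (4Z,6R,7S,8S,9R,10R)-6,9-dihydroxy-8-[(2R)-2-methylbutanoyloxy]-1-oxo-3,10-epoxygermacra-2,4,11(13)-trien-12-oate (ring B closed, lactone still open) | C=C(C(=O)OC)[C@H]1[C@H](O)/C=C(/C)C2=CC(=O)[C@](C)(O2)[C@H](O)[C@H]1OC(=O)[C@H](C)CC | intermediate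
32 | (4Z,6R,7S,8S,9R,10R)-9-hydroxy-8-[(2R)-2-methylbutanoyloxy]-1-oxo-3,10-epoxygermacra-2,4,11(13)-trien-12,6-olide (CNP0146060.1) | C=C1C(=O)O[C@@H]2/C=C(/C)C3=CC(=O)[C@](C)(O3)[C@H](O)[C@@H](OC(=O)[C@H](C)CC)[C@@H]12 | target

**Count and risks**

Total step count: 17. Longest linear sequence: 16 steps (steps 1–4 and 6–17; step 5 is the only side branch).

Step 9 (key step). What may go wrong: 1,2-hydride shift from the C10 methyl group in the carbenoid before the ester oxygen arrives; direct attack of the carbenoid on the ketene acetal; sluggish or wrongly oriented addition of the electron-rich alkene to the alkoxy-stabilised ylide; weak discrimination between the two ylide faces. Fallback (ring A built by stepwise ionic chemistry, without cycloaddition): it sets out from acid chloride 17 and comes back at 23. ZnCl2-mediated C-acylation of 2,3-bis(trimethylsilyloxy)but-2-ene (from butane-2,3-dione) by 17 should give the silyloxy diketone F1 as a mixture at C10. LiN(SiMe3)2 at −78 °C would enolise the methyl ketone, whose carbon C2 takes over the acyl group from O8 (Claisen-type acyl transfer, the classical base route from α-acyloxy ketones to 3(2H)-furanones), and acidic work-up removes the silyl group to give the hydroxy triketone F2. TsOH would then close and dehydrate F2 to 23 together with the C10 epimer F3, to be separated. The price is that C10 is no longer controlled and that C8–H is exposed to base.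

Step 17. What may go wrong: intermolecular allylation (oligomers) in place of ring closure; Z to E isomerisation of the enal before closure; closure with the syn sense at C6/C7, which would lead to the cis-fused lactone; attack on the wrong face of C7. Fallback (C6 set by ketone reduction, not by the C–C bond formation): it sets out from 30 and comes back at 31. If the closure gives the 6-epi hydroxy ester F4, which like 31 should need acid to lactonise and can therefore be intercepted, MnO2 would oxidise its allylic C6 alcohol (C9–OH is not allylic) to the ring B enone F5. Luche reduction (NaBH4, CeCl3, MeOH, −78 °C), with hydride entering from the ring periphery, should then give 31, which is lactonised as in step 17. This does not repair a wrong configuration at C7.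

Step 12. What may go wrong: poor facial selectivity if the quaternary C10 overrides the C8 stereocentre; migration of the acyl group from O8 to the new O9 alkoxide; over-reduction of ring A. Fallback (catalyst control in place of substrate control): it sets out from 25 and comes back at 26. Corey–Bakshi–Shibata reduction with (S)-2-methyl-CBS-oxazaborolidine and catecholborane in toluene at −60 °C, the quaternary C10 side acting as the large substituent, should deliver hydride to the face that gives 9R; the neutral boron alkoxide does not promote acyl shift. No compound beyond the list arises (F0).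

**Further compounds**

F1 | step 9 | methyl (2E,4S)-4-{[(2Z)-4-(TBS-oxy)-2-methylbut-2-enoyl]oxy}-6-methyl-5,7-dioxo-2-[(PMB-oxy)methyl]-6-[(trimethylsilyl)oxy]oct-2-enoate (both C6 epimers) | COC(=O)/C(COCc1ccc(OC)cc1)=C/[C@H](OC(=O)/C(C)=C\CO[Si](C)(C)C(C)(C)C)C(=O)C(C)(O[Si](C)(C)C)C(C)=O
F2 | step 9 | methyl (2E,4S,10Z)-12-(TBS-oxy)-4,6-dihydroxy-6,10-dimethyl-5,7,9-trioxo-2-[(PMB-oxy)methyl]dodeca-2,10-dienoate (both C6 epimers) | COC(=O)/C(COCc1ccc(OC)cc1)=C/[C@H](O)C(=O)C(C)(O)C(=O)CC(=O)/C(C)=C\CO[Si](C)(C)C(C)(C)C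
F3 | step 9 | C10 epimer of 23: methyl (2E,4S)-5-[(2R)-5-[(2Z)-4-(TBS-oxy)but-2-en-2-yl]-2-methyl-3-oxo-2,3-dihydrofuran-2-yl]-4-hydroxy-2-[(PMB-oxy)methyl]-5-oxopent-2-enoate | O=C1C=C(/C(C)=C\CO[Si](C)(C)C(C)(C)C)O[C@@]1(C)C(=O)[C@@H](O)/C=C(\COCc2ccc(OC)cc2)C(=O)OC
F4 | step 17 | C6 epimer of 31: methyl (4Z,6S,7S,8S,9R,10R)-6,9-dihydroxy-8-[(2R)-2-methylbutanoyloxy]-1-oxo-3,10-epoxygermacra-2,4,11(13)-trien-12-oate | C=C(C(=O)OC)[C@H]1[C@@H](O)/C=C(/C)C2=CC(=O)[C@](C)(O2)[C@H](O)[C@H]1OC(=O)[C@H](C)CC
F5 | step 17 | methyl (4Z,7R,8S,9R,10R)-9-hydroxy-8-[(2R)-2-methylbutanoyloxy]-1,6-dioxo-3,10-epoxygermacra-2,4,11(13)-trien-12-oate | C=C(C(=O)OC)[C@H]1C(=O)/C=C(/C)C2=CC(=O)[C@](C)(O2)[C@H](O)[C@H]1OC(=O)[C@H](C)CC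
F0 | step 12 | none | none
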